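The C1–C8a bond of the pyran ring is made first, inside a temporary ring. The target carries the C7 tertiary hydroxyl and the C1 methylene on the same face of the carbocycle (ring A). A (bromomethyl)dimethylsilyl ether on O7 of a methyl shikimate-derived cyclohexene therefore delivers C1 by 6-exo radical cyclization onto C8a, the enoate β-carbon, closing an oxasilacyclohexane and fixing C8a from C7 in one operation. Tamao oxidation then cleaves the tether to the C1 hydroxymethyl group. The shikimate carboxyl carbon becomes C4 (lactone, then alkyne); Sonogashira coupling, gold-catalysed 6-endo closure of O2–C3 and chlorination at C5 complete the target.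

Key step: step 5

Remark: all ring positions carry the locants of the target (O2, C1, C3, C4, C4a, C5 to C8, C8a); methyl shikimate, ethyl (S)-3-hydroxybutanoate and all reagents are taken as commercial, and the C4a centre formed in step 5 is of no consequence because it becomes sp2 in step 9.

Step 1
Reactants: 1 methyl shikimate
Product: 2 methyl 3,5-bis-O-(tert-butyldimethylsilyl)shikimate
Conditions: TBSCl (2.2 equiv), imidazole, DMF, 0 °C
Reagents that add atoms: tert-butyldimethylsilyl chloride, CC(C)(C)[Si](C)(C)Cl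
Why: Regioselective silylation: the C7 hydroxyl is flanked by both other hydroxyls and should be too hindered to react once its neighbours on C6 and C8 carry the bulky silyl groups.

Step 2
Reactants: 2 methyl 3,5-bis-O-(tert-butyldimethylsilyl)shikimate
Product: 3 methyl (3R,5R)-3,5-bis(silyloxy)-4-oxocyclohex-1-ene-1-carboxylate
Conditions: DMP, NaHCO3, CH2Cl2, 0 °C to rt
Reagents that add atoms: none
Why: Dess–Martin oxidation of the single free secondary alcohol under buffered, non-basic conditions avoids enolization of the ketone toward the doubly activated C8–H.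

Step 3
Reactants: 3 methyl (3R,5R)-3,5-bis(silyloxy)-4-oxocyclohex-1-ene-1-carboxylate
Product: 4 methyl (3R,4S,5R)-3,5-bis(silyloxy)-4-hydroxy-4-methylcyclohex-1-ene-1-carboxylate
Conditions: MeMgBr, CeCl3, THF, −78 °C
Reagents that add atoms: methylmagnesium bromide, C[Mg]Br
Why: Organocerium-mediated Grignard 1,2-addition is chemoselective for the ketone over the enoate and suppresses enolization, and attack anti to the pseudoaxial allylic C8 silyloxy group of the shikimate half-chair (polar Felkin–Anh control) should place the methyl trans and the new C7 hydroxyl cis to O8.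

Step 4
Reactants: 4 methyl (3R,4S,5R)-3,5-bis(silyloxy)-4-hydroxy-4-methylcyclohex-1-ene-1-carboxylate
Product: 5 O7-(bromomethyl)dimethylsilyl ether of 4
Conditions: BrCH2SiMe2Cl, Et3N, DMAP, CH2Cl2, rt
Reagents that add atoms: (bromomethyl)chlorodimethylsilane, C[Si](C)(Cl)CBr
Why: Silylation of the tertiary alcohol with a small chlorosilane activated by DMAP installs the radical precursor on O7, the oxygen that must end up cis to C1.

Step 5
Reactants: 5 O7-(bromomethyl)dimethylsilyl ether of 4
Product: 6 bicyclic siloxane methyl 8,9-bis(silyloxy)-1,3,3-trimethyl-2-oxa-3-silabicyclo[3.3.1]nonane-6-carboxylate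
Conditions: Bu3SnH (1.3 equiv, syringe pump), AIBN (cat.), PhH (0.005 M), 80 °C
Reagents that add atoms: none
Why: Bu3Sn• abstracts bromine from 5 to give a nucleophilic α-silyl methyl radical that adds to C8a, the β-carbon of the enoate, and the resulting α-ester radical at C4a is reduced by Bu3SnH. The closest known reaction type is the Stork–Nishiyama silicon-tethered radical cyclization of (bromomethyl)dimethylsilyl ethers, here in its homoallylic variant. The closure is 6-exo-trig and forms the 1-oxa-2-silacyclohexane ring O7–Si–C1–C8a–C8–C7, which bridges C7 and C8a of ring A. The new stereocentre C8a is controlled by the C7 oxygen: the three-atom tether on the axial C7–O bond can reach only the face of the ring that carries this oxygen, so C1 should end up cis to O7 and O8, whereas the C4a centre formed on hydrogen transfer is erased later. The step needs 6-exo rather than 7-endo attack and cyclization faster than direct reduction; polarity-matched addition to the unsubstituted β-carbon with formation of a stabilized radical secures the first, slow addition of the stannane at high dilution the second.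

Step 6
Reactants: 6 bicyclic siloxane
Product: 8 cis-fused lactone 4,6-bis(silyloxy)-5-hydroxy-5-methylhexahydro-2-benzofuran-1(3H)-one, via diol ester 7 (not isolated)
Conditions: KF, KHCO3, 30% H2O2, THF/MeOH, 40 °C; then PPTS (cat.), CH2Cl2, rt
Reagents that add atoms: hydrogen peroxide, OO
Why: Tamao oxidation converts the C1–Si bond of the alkoxysilane into C1–OH and frees O7, and the cis γ-hydroxy ester then lactonizes, masking C1–OH and C4 together.

Step 7
Reactants: 8 cis-fused lactone
Product: 11 5-ethynyl-4-(hydroxymethyl)-2-methylcyclohexane-1,2,3-triol, via lactol 9 (not isolated), via bis-silyl alkynyl diol 10 (not isolated)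
Conditions: iBu2AlH, CH2Cl2, −78 °C; then MeOH, K2CO3, dimethyl (1-diazo-2-oxopropyl)phosphonate, −78 °C to rt; then HCl/MeOH (pH 1), rt
Reagents that add atoms: dimethyl (1-diazo-2-oxopropyl)phosphonate, COP(=O)(OC)C(=[N+]=[N-])C(C)=O
Why: iBu2AlH reduces the γ-lactone only to the lactol, whose open hydroxy aldehyde undergoes Ohira–Bestmann (Seyferth–Gilbert) homologation to the terminal alkyne C4≡C3–H, and acidic methanolysis in the same methanol solution then removes both silyl ethers.

Step 8
Reactants: 11 ethynyl tetraol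
Product: 12 O1,O8-di-tert-butylsilylene derivative of 11
Conditions: tBu2Si(OTf)2, 2,6-lutidine, DMF, −40 to 0 °C
Reagents that add atoms: di-tert-butylsilyl bis(trifluoromethanesulfonate), CC(C)(C)[Si](OS(=O)(=O)C(F)(F)F)(OS(=O)(=O)C(F)(F)F)C(C)(C)C
Why: Silylene protection: the reagent reacts first at the primary C1–OH and closes the favoured six-membered ring onto the cis C8–OH, leaving the C6 and the tertiary C7 hydroxyls free.

Step 9
Reactants: 12 silylene diol
Product: 13 silylene-protected 3-ethynyl-6-hydroxy-6-methylcyclohex-2-enone (ynenone)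
Conditions: IBX (3.5 equiv), DMSO/PhF, 75 °C
Reagents that add atoms: none
Why: IBX oxidizes the C6 alcohol to the ketone and then dehydrogenates it (IBX-mediated α,β-dehydrogenation) toward C5–C4a, the only enolizable side because C7 is quaternary, which also erases the C4a stereocentre.

Step 10
Reactants: 14 ethyl (S)-3-hydroxybutanoate
Product: 15 ethyl (2S,3S)-3-hydroxy-2-methylbutanoate
Conditions: LiN(iPr)2 (2.2 equiv), THF, −50 °C; MeI, DMPU, −78 to −20 °C
Reagents that add atoms: iodomethane, CI
Why: Fráter–Seebach alkylation: the chelated dianion is methylated anti to the C3 substituent, setting the (2S,3S) anti relationship that becomes C5′ and C6′ of the side chain.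

Step 11
Reactants: 15 ethyl (2S,3S)-3-hydroxy-2-methylbutanoate
Product: 16 ethyl (2S,3S)-3-(tert-butyldimethylsilyloxy)-2-methylbutanoate
Conditions: TBSCl, imidazole, DMF, rt
Reagents that add atoms: tert-butyldimethylsilyl chloride, CC(C)(C)[Si](C)(C)Cl
Why: Standard silylation protects the secondary alcohol for the reduction and olefination steps.

Step 12
Reactants: 16 silyl ether ester
Product: 17 (2S,3S)-3-(tert-butyldimethylsilyloxy)-2-methylbutanal
Conditions: iBu2AlH, CH2Cl2, −78 °C
Reagents that add atoms: none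
Why: Partial iBu2AlH reduction at −78 °C stops at the aldehyde through the stable tetrahedral aluminate, and cold work-up limits epimerization of the α-stereocentre.

Step 13
Reactants: 17 aldehyde
Product: 18 (2E,4R,5S)-5-(tert-butyldimethylsilyloxy)-2,4-dimethylhex-2-enal
Conditions: Ph3P=C(Me)CHO, PhMe, 90 °C
Reagents that add atoms: 2-(triphenylphosphoranylidene)propanal, CC(C=O)=P(c1ccccc1)(c1ccccc1)c1ccccc1
Why: Wittig olefination with the stabilized formyl ylide should give the E trisubstituted enal; the change of descriptor at the methyl-bearing carbon is a priority change only.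

Step 14
Reactants: 18 enal
Product: 19 (1E,3E,5R,6S)-1-iodo-3,5-dimethyl-6-(tert-butyldimethylsilyloxy)hepta-1,3-diene
Conditions: CrCl2, CHI3, THF, 0 °C
Reagents that add atoms: iodoform, IC(I)I
Why: Takai olefination converts the aldehyde into the E vinyl iodide through the geminal dichromium species.

Step 15
Reactants: 13 ynenone; 19 dienyl iodide
Product: 20 silyl-protected dienynyl enone
Conditions: Pd(PPh3)2Cl2 (5 mol%), CuI (10 mol%), Et3N, THF, rt
Reagents that add atoms: none
Why: Sonogashira coupling joins the terminal alkyne carbon C3 to the vinyl iodide with retention of the E geometry, and the mild amine base should leave the enone and the free tertiary alcohol untouched.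

Step 16
Reactants: 20 silyl-protected dienynyl enone
Product: 22 deschloro target, via desilylated ynenone 21 (not isolated)
Conditions: HF·pyridine, pyridine, THF, 0 °C to rt; then Ph3PAuNTf2 (2 mol%), CH2Cl2, rt
Reagents that add atoms: none
Why: Acidic fluoride removes the silylene and the silyl ether without generating alkoxides that could trigger retro-aldol opening, and gold-catalysed 6-endo-dig hydroalkoxylation (an oxa-Michael type 1,6-addition) of C1–OH to the polarized ynenone at C3, followed by protonation at C4, should give the vinylogous ester.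

Step 17
Reactants: 22 deschloro target
Product: 23 target CNP0536300.1
Conditions: NCS (1.05 equiv), MeCN, 0 °C
Reagents that add atoms: N-chlorosuccinimide, O=C1CCC(=O)N1Cl
Why: Electrophilic chlorination with NCS should occur at C5, the terminal and most nucleophilic carbon of the push–pull dienyl ether O2–C3=C4–C4a=C5–C6=O, with loss of the C5 proton restoring conjugation.

Compound list
1 | methyl (−)-shikimate, methyl (3R,4S,5R)-3,4,5-trihydroxycyclohex-1-ene-1-carboxylate | COC(=O)C1=C[C@@H](O)[C@@H](O)[C@H](O)C1 | starting material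
2 | methyl (3R,4S,5R)-3,5-bis[(tert-butyldimethylsilyl)oxy]-4-hydroxycyclohex-1-ene-1-carboxylate | COC(=O)C1=C[C@@H](O[Si](C)(C)C(C)(C)C)[C@@H](O)[C@H](O[Si](C)(C)C(C)(C)C)C1 | intermediate
3 | methyl (3R,5R)-3,5-bis[(tert-butyldimethylsilyl)oxy]-4-oxocyclohex-1-ene-1-carboxylate | COC(=O)C1=C[C@@H](O[Si](C)(C)C(C)(C)C)C(=O)[C@H](O[Si](C)(C)C(C)(C)C)C1 | intermediate
4 | methyl (3R,4S,5R)-3,5-bis[(tert-butyldimethylsilyl)oxy]-4-hydroxy-4-methylcyclohex-1-ene-1-carboxylate (C7–OH cis to O8, methyl cis to O6) | COC(=O)C1=C[C@@H](O[Si](C)(C)C(C)(C)C)[C@@](C)(O)[C@H](O[Si](C)(C)C(C)(C)C)C1 | intermediate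
5 | methyl (3R,4S,5R)-4-{[(bromomethyl)dimethylsilyl]oxy}-3,5-bis[(tert-butyldimethylsilyl)oxy]-4-methylcyclohex-1-ene-1-carboxylate | COC(=O)C1=C[C@@H](O[Si](C)(C)C(C)(C)C)[C@@](C)(O[Si](C)(C)CBr)[C@H](O[Si](C)(C)C(C)(C)C)C1 | intermediate
6 | methyl 8,9-bis[(tert-butyldimethylsilyl)oxy]-1,3,3-trimethyl-2-oxa-3-silabicyclo[3.3.1]nonane-6-carboxylate (O7–SiMe2–C1 bridge from C7 to C8a, C1 cis to O7 and O8, ester cis to C1) | COC(=O)[C@H]1[C@@H]2[C@@H](O[Si](C)(C)C(C)(C)C)[C@@](C)(O[Si](C)(C)C2)[C@H](O[Si](C)(C)C(C)(C)C)C1 | intermediate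
7 | methyl 3,5-bis[(tert-butyldimethylsilyl)oxy]-4-hydroxy-2-(hydroxymethyl)-4-methylcyclohexane-1-carboxylate (hydroxymethyl, C7–OH and O8 on one face) | COC(=O)[C@H]1[C@@H](CO)[C@@H](O[Si](C)(C)C(C)(C)C)[C@@](C)(O)[C@H](O[Si](C)(C)C(C)(C)C)C1 | intermediate
8 | cis-fused 4,6-bis[(tert-butyldimethylsilyl)oxy]-5-hydroxy-5-methylhexahydro-2-benzofuran-1(3H)-one (lactone C4(=O)–O–C1) | O=C1OC[C@H]2[C@@H](O[Si](C)(C)C(C)(C)C)[C@@](C)(O)[C@H](O[Si](C)(C)C(C)(C)C)C[C@@H]12 | intermediate
9 | lactol of 8, 4,6-bis[(tert-butyldimethylsilyl)oxy]-5-methyloctahydro-2-benzofuran-1,5-diol (anomeric mixture) | OC1OC[C@H]2[C@@H](O[Si](C)(C)C(C)(C)C)[C@@](C)(O)[C@H](O[Si](C)(C)C(C)(C)C)C[C@@H]12 | intermediate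
10 | [6-ethynyl-2,4-bis[(tert-butyldimethylsilyl)oxy]-3-hydroxy-3-methylcyclohexyl]methanol (O6,O8-bis-silyl ether of 11) | C#C[C@H]1[C@@H](CO)[C@@H](O[Si](C)(C)C(C)(C)C)[C@@](C)(O)[C@H](O[Si](C)(C)C(C)(C)C)C1 | intermediate
11 | 5-ethynyl-4-(hydroxymethyl)-2-methylcyclohexane-1,2,3-triol (C1H2OH, C8–OH and C7–OH on one face, C6–OH on the other) | C#C[C@H]1[C@@H](CO)[C@@H](O)[C@@](C)(O)[C@H](O)C1 | intermediate
12 | 2,2-di-tert-butyl-5-ethynyl-8-methylhexahydro-4H-1,3,2-benzodioxasiline-7,8-diol (silylene across O1 and O8) | C#C[C@H]1[C@H]2CO[Si](C(C)(C)C)(C(C)(C)C)O[C@H]2[C@@](C)(O)[C@H](O)C1 | intermediate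
13 | 2,2-di-tert-butyl-5-ethynyl-8-hydroxy-8-methyl-4a,8a-dihydro-4H-1,3,2-benzodioxasilin-7(8H)-one (ynenone, C4a=C5–C6=O) | C#CC1=CC(=O)[C@](C)(O)[C@@H]2O[Si](C(C)(C)C)(C(C)(C)C)OC[C@H]12 | intermediate
14 | ethyl (S)-3-hydroxybutanoate | CCOC(=O)C[C@H](C)O | starting material
15 | ethyl (2S,3S)-3-hydroxy-2-methylbutanoate (anti) | CCOC(=O)[C@@H](C)[C@H](C)O | intermediate
16 | ethyl (2S,3S)-3-[(tert-butyldimethylsilyl)oxy]-2-methylbutanoate | CCOC(=O)[C@@H](C)[C@H](C)O[Si](C)(C)C(C)(C)C | intermediate
17 | (2S,3S)-3-[(tert-butyldimethylsilyl)oxy]-2-methylbutanal | O=C[C@@H](C)[C@H](C)O[Si](C)(C)C(C)(C)C | intermediate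
18 | (2E,4R,5S)-5-[(tert-butyldimethylsilyl)oxy]-2,4-dimethylhex-2-enal | O=C/C(C)=C/[C@@H](C)[C@H](C)O[Si](C)(C)C(C)(C)C | intermediate
19 | (1E,3E,5R,6S)-6-[(tert-butyldimethylsilyl)oxy]-1-iodo-3,5-dimethylhepta-1,3-diene | I/C=C/C(C)=C/[C@@H](C)[C@H](C)O[Si](C)(C)C(C)(C)C | intermediate
20 | ynenone 13 carrying the (3E,5E,7R,8S)-8-silyloxy-5,7-dimethylnona-3,5-dien-1-ynyl chain at C4a (silylene and silyl ether retained) | CC(/C=C/C#CC1=CC(=O)[C@](C)(O)[C@@H]2O[Si](C(C)(C)C)(C(C)(C)C)OC[C@H]12)=C\[C@@H](C)[C@H](C)O[Si](C)(C)C(C)(C)C | intermediate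
21 | fully desilylated 20: 5,6-dihydroxy-4-(hydroxymethyl)-6-methyl-3-dienynyl-cyclohex-2-enone with free side-chain alcohol | CC(/C=C/C#CC1=CC(=O)[C@](C)(O)[C@H](O)[C@@H]1CO)=C\[C@@H](C)[C@H](C)O | intermediate
22 | (7R,8R,8aS)-7,8-dihydroxy-3-[(1E,3E,5R,6S)-6-hydroxy-3,5-dimethylhepta-1,3-dien-1-yl]-7-methyl-1,7,8,8a-tetrahydro-6H-isochromen-6-one | CC(/C=C/C1=CC2=CC(=O)[C@](C)(O)[C@H](O)[C@@H]2CO1)=C\[C@@H](C)[C@H](C)O | intermediate
23 | (7R,8R,8aS)-5-chloro-7,8-dihydroxy-3-[(1E,3E,5R,6S)-6-hydroxy-3,5-dimethylhepta-1,3-dien-1-yl]-7-methyl-1,7,8,8a-tetrahydro-6H-isochromen-6-one | CC(/C=C/C1=CC2=C(Cl)C(=O)[C@](C)(O)[C@H](O)[C@@H]2CO1)=C\[C@@H](C)[C@H](C)O | target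

Total step count: 17. Longest linear sequence: 12 steps (steps 1 to 9 and 15 to 17, from methyl shikimate); the side chain takes 5 steps (10 to 14) before the coupling.

Steps most likely to fail

Step 3. Poor facial selectivity in the methyl addition is the main concern: the ketone is flanked by two silyloxy groups on opposite faces, so attack from the face of O8 would give the C7 epimer. The fallback reverses which group is delivered to C7. From 3, Takai–Lombardo methylenation (Zn, CH2Br2, TiCl4, THF) gives the exocyclic alkene methyl 3,5-bis(silyloxy)-4-methylidenecyclohex-1-ene-1-carboxylate F1. Mukaiyama hydration (Mn(dpm)3 cat., PhSiH3, O2, iPrOH) of this electron-rich 1,1-disubstituted alkene then introduces oxygen, not carbon, at C7 and comes back to the route at 4. If steric approach favours one face for an incoming group, that preference now places the hydroxyl there.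

Step 5. Premature reduction of the α-silyl radical, or failure of the hindered tertiary silyl ether to reach the conformer with the axial C7–O bond, would give the uncyclized trimethylsilyl ether. The fallback keeps the same bond and a temporary silicon ring but uses the classical five-membered closure from the allylic oxygen. From 4, Bu4NF gives the triol methyl 3,4,5-trihydroxy-4-methylcyclohex-1-ene-1-carboxylate F2, and BrCH2SiMe2Cl (2.2 equiv, Et3N) silylates the two secondary hydroxyls to the bis(bromomethylsilyl) ether F3. With Bu3SnH/AIBN the O8-tethered radical should close by 5-exo attack on C8a, cis to O8, while the O6 tether is reduced to a trimethylsilyl ether, giving the oxasilolane F4. Tamao oxidation (KF, KHCO3, H2O2) with lactonization gives the triol lactone F5, and iBu2AlH followed by the Ohira–Bestmann reagent comes back to the route at 11.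

Step 17. Chlorination at other nucleophilic sites (C4 or the side-chain diene) or over-chlorination of the unprotected final intermediate is possible. The fallback installs chlorine on ring A before the side chain is present and also replaces step 9. From 12, Dess–Martin oxidation gives the C6 ketone F6, SO2Cl2 gives the 5,5-dichloro ketone F7, and DBU eliminates HCl across C5–C4a to the 5-chloro ynenone F8. Sonogashira coupling with 19 gives the chlorinated dienynyl enone F9. HF·pyridine followed by Ph3PAuNTf2 then passes through the desilylated chloro ynenone F10 (not isolated) and comes back to the route at 23.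

Further compounds
F1 | step 3 | methyl (3R,5R)-3,5-bis[(tert-butyldimethylsilyl)oxy]-4-methylidenecyclohex-1-ene-1-carboxylate | COC(=O)C1=C[C@@H](O[Si](C)(C)C(C)(C)C)C(=C)[C@H](O[Si](C)(C)C(C)(C)C)C1
F2 | step 5 | methyl (3R,4S,5R)-3,4,5-trihydroxy-4-methylcyclohex-1-ene-1-carboxylate | COC(=O)C1=C[C@@H](O)[C@@](C)(O)[C@H](O)C1
F3 | step 5 | methyl 3,5-bis{[(bromomethyl)dimethylsilyl]oxy}-4-hydroxy-4-methylcyclohex-1-ene-1-carboxylate | COC(=O)C1=C[C@@H](O[Si](C)(C)CBr)[C@@](C)(O)[C@H](O[Si](C)(C)CBr)C1
F4 | step 5 | cis-fused 1-oxa-2-silacyclopentane (O8–SiMe2–C1 ring on C8 and C8a) with C7–OH free, O6 trimethylsilyl ether and C4a methyl ester | COC(=O)[C@H]1[C@H]2C[Si](C)(C)O[C@H]2[C@@](C)(O)[C@H](O[Si](C)(C)C)C1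
F5 | step 5 | cis-fused 4,5,6-trihydroxy-5-methylhexahydro-2-benzofuran-1(3H)-one | O=C1OC[C@H]2[C@@H](O)[C@@](C)(O)[C@H](O)C[C@@H]12
F6 | step 17 | 2,2-di-tert-butyl-5-ethynyl-8-hydroxy-8-methylhexahydro-4H-1,3,2-benzodioxasilin-7-one (C6 ketone of 12) | C#C[C@H]1[C@H]2CO[Si](C(C)(C)C)(C(C)(C)C)O[C@H]2[C@@](C)(O)C(=O)C1
F7 | step 17 | 5,5-dichloro derivative of F6 (C5 gem-dichloride) | C#C[C@H]1[C@H]2CO[Si](C(C)(C)C)(C(C)(C)C)O[C@H]2[C@@](C)(O)C(=O)C1(Cl)Cl
F8 | step 17 | 5-chloro analogue of ynenone 13 | C#CC1=C(Cl)C(=O)[C@](C)(O)[C@@H]2O[Si](C(C)(C)C)(C(C)(C)C)OC[C@H]12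
F9 | step 17 | 5-chloro analogue of 20 | CC(/C=C/C#CC1=C(Cl)C(=O)[C@](C)(O)[C@@H]2O[Si](C(C)(C)C)(C(C)(C)C)OC[C@H]12)=C\[C@@H](C)[C@H](C)O[Si](C)(C)C(C)(C)C
F10 | step 17 | 5-chloro analogue of 21 (desilylated chloro ynenone) | CC(/C=C/C#CC1=C(Cl)C(=O)[C@](C)(O)[C@H](O)[C@@H]1CO)=C\[C@@H](C)[C@H](C)O
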